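Which flask ends with more target after 2.0 h: Wednesday's, with 2 mol% of initiator and the substrate in 3 portions, or Tuesday's, with 4 mol% and everything in at the start?

| flask | substrate | solid reagent | initiator | remark | time |
|---|---|---|---|---|---|
| zeta | 0.050 M (in portions, 3) | 4 equiv | 1.7 mol% | run made earlier; portions every 40 min |  |
| gamma | 0.050 M (in portions, 3) | 4 equiv | 2.7 mol% | run made earlier; portions every 40 min |  |
| delta | 0.050 M (in portions, 3) | 4 equiv | 4.5 mol% | run made earlier; portions every 40 min |  |
| Wednesday's | 0.050 M (in portions, 3) | 4.00 equiv | 2 mol% | the portions of substrate follow each other after 40 min, the first at the start | 2.0 h |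
| Tuesday's | 0.050 M | 4.00 equiv | 4 mol% | everything together at the start | 2.0 h |

| run | time / min | target / % |
|---|---|---|
| zeta | 10.0 | 3.6 |
| zeta | 30.0 | 11.0 |
| zeta | 60.0 | 27.3 |
| zeta | 80.0 | 31.6 |
| zeta | 120 | 46.6 |
| gamma | 10.0 | 5.1 |
| gamma | 30.0 | 15.0 |
| gamma | 60.0 | 30.6 |
| gamma | 80.0 | 36.0 |
| gamma | 120 | 54.7 |
| delta | 10.0 | 4.0 |
| delta | 20.0 | 12.0 |
| delta | 30.0 | 17.0 |
| delta | 60.0 | 33.7 |
| delta | 120 | 61.7 |

(readings scatter by 1 percentage point)

- the flask that ends with the higher amount of target, in percent of the substrate charged, or "neither" when 2 percentage points or less lies between them (Wednesday's / Tuesday's / neither)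
- final target, as a percentage of the substrate charged, in Wednesday's
- final target, as a percentage of the substrate charged, in Tuesday's

- solid, in amounts per volume of the solution: solid reagent
- the numbers in the tables scatter with a standard deviation of 1 percentage point
- at the start none of the solid reagent is in solution

1. Write the balance of the substrate, the limiting reagent against 4.00 equiv of solid reagent: what was charged equals what is left, plus target, plus whatever else took it. The readings show target and nothing else, so that last term stays open.

2. The bench rule is that target climbs at a steady pace, whatever the portions do. The gamma run reads 30.6% at 60.0 min and 54.7% at 120 min.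

3. Interpolating the last readings on the initiator loading, I get 49.0% for Wednesday's flask and 59.8% for Tuesday's.

4. Divide the flask time by these fractions: 201 min for Tuesday's flask, 245 min for Wednesday's. Each is the cover time, how long the whole charge lasts if target is its sole outlet at the rule's pace.

5. Here is the border. The zeta, gamma and delta runs each began on 0.0167 M of substrate, while Tuesday's flask starts on 0.050 M, 3 times as much. So I commit to my figure for Wednesday's flask, whose recipe lies between two runs, and do not commit to my figure for Tuesday's.

6. The forecast says Tuesday's, with 49% (45% to 53%) for Wednesday's flask and 67% (57% to 79%) for Tuesday's, a figure above my 59.8%. Its ground is that “Tuesday's flask ends higher because it has twice the initiator”.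

    initiator → 2 initiating radical (k = 1.90 × 10⁻⁴ s⁻¹)
    substrate + initiating radical → capped initiator + first chain carrier (k = 74000 M⁻¹ s⁻¹)
    coupling partner + first chain carrier → target + second chain carrier (k = 36000 M⁻¹ s⁻¹)
    substrate + second chain carrier → by-product + first chain carrier (k = 3700 M⁻¹ s⁻¹)
    2 first chain carrier → ended chains A (k = 1.40 × 10⁷ M⁻¹ s⁻¹)
    2 second chain carrier → ended chains B (k = 7.50 × 10⁶ M⁻¹ s⁻¹)
    2 substrate → homo dimer (k = 0.0150 M⁻¹ s⁻¹)
    solid reagent ⇌ coupling partner, rate k8*(cs8 - [coupling partner]) while solid is left; crystals form when [coupling partner] > cs8 (solubility = 26.0 mM, k = 2.40 × 10⁻⁴ s⁻¹)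

7. The flask gives Wednesday's: 49.3% in Wednesday's against 32.7% in Tuesday's. In Tuesday's flask at 1.00 h, substrate stands at 3.59% with 65.1% of the charge as homo dimer. The cover time puts target there at 29.9%, and Tuesday's flask holds 29.2%. In Wednesday's flask, the 9.0% of substrate left at the end is worth 22.1 min of cover time. Read at 8.0 h, Wednesday's flask holds 56.5% of target, with 0.17% of substrate left.

The runs are simulated for an exercise, and the scatter is random.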